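The ten-membered ring is opened at C3–C4, where the C3 carbinol adjoins C4 of the 4,5-epoxide. An intramolecular Nozaki–Hiyama–Kishi reaction adds a (Z)-C4 alkenylchromium to a C3 aldehyde and so makes, in one operation, the C3–C4 bond, the carbocycle, the C3 stereocentre and the (Z)-allylic alcohol whose hydroxyl then steers the 4,5-epoxidation. The precursor is an open chain (C3 to C5 through C1, C10, C9, C8, C7, C6) with a C3 aldehyde, the cis-1,10-epoxide, the C9 acetate, the C8 angelate, the C7 isopropenyl group and a (Z)-C4 iodoalkene. Its epoxide comes from a Sharpless epoxidation, C7 and C8 from a (Z)-allylboration.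

Key step: step 22

Assumption: aldehyde 1 is taken as a catalogue compound; it is otherwise one oxidation away from the commercial mono-TBDPS ether of propane-1,3-diol.

Conventions: atom labels C1–C10 follow the ring of the target (C1/C10 and C4/C5 are the epoxide carbons, C11 is the isopropenyl carbon on C7, C12 its methylene carbon) and are kept for the open-chain intermediates. TBDPS = tert-butyldiphenylsilyl, TES = triethylsilyl, PMB = 4-methoxybenzyl, pin = pinacolato, cod = cycloocta-1,5-diene, PCy3 = tricyclohexylphosphine.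

**Western fragment (C3–C2–C1–C10–C9–C8)**

Step 1
Reactants: 1 3-(TBDPS-oxy)propanal; 2 ethyl 2-[bis(2,2,2-trifluoroethoxy)phosphoryl]propanoate
Product: 4 ethyl (2Z)-5-(TBDPS-oxy)-2-methylpent-2-enoate, via potassium phosphonate anion 3 (not isolated)
Conditions: KN(SiMe3)2, 18-crown-6, THF, −78 °C
Reagents that add atoms: none
Why: Still–Gennari variant of the Horner–Wadsworth–Emmons olefination; the trifluoroethyl phosphonate eliminates from the kinetic adduct and should give the (Z)-enoate with C9 and C2 cis, the geometry the cis-1,10-epoxide requires.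

Step 2
Reactants: 4 ethyl (2Z)-5-(TBDPS-oxy)-2-methylpent-2-enoate
Product: 5 (2Z)-5-(TBDPS-oxy)-2-methylpent-2-en-1-ol
Conditions: i-Bu2AlH, CH2Cl2, −78 °C
Reagents that add atoms: none
Why: Hydride reduction of an α,β-unsaturated ester with i-Bu2AlH goes 1,2 at low temperature and leaves the alkene geometry and the silyl ether untouched.

Step 3
Reactants: 5 (2Z)-5-(TBDPS-oxy)-2-methylpent-2-en-1-ol
Product: 6 cis-epoxy alcohol (C9 primary alcohol, 1,10-epoxide)
Conditions: Ti(OiPr)4 (10 mol %), L-(+)-diisopropyl tartrate (12 mol %), t-BuOOH, 4 Å molecular sieves, CH2Cl2, −20 °C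
Reagents that add atoms: tert-butyl hydroperoxide, CC(C)(C)OO
Why: Sharpless asymmetric epoxidation of a (Z)-2-methyl allylic alcohol; the L-(+)-tartrate–titanium catalyst delivers oxygen to one alkene face and should set C1 and C10 as in the target, the Z geometry becoming the cis-epoxide.

Step 4
Reactants: 6 cis-epoxy alcohol
Product: 7 epoxy aldehyde (C9 aldehyde)
Conditions: Dess–Martin periodinane, pyridine, CH2Cl2, 0 → 23 °C
Reagents that add atoms: none
Why: Dess–Martin oxidation of the primary epoxy alcohol under pyridine buffering; the α-carbon (C10) is quaternary, so the aldehyde cannot epimerise.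

Step 5
Reactants: 7 epoxy aldehyde
Product: 8 erythro vinyl carbinol (9S)
Conditions: CH2=CHMgBr, THF, −78 °C
Reagents that add atoms: vinylmagnesium bromide, C=C[Mg]Br
Why: Grignard 1,2-addition under Cornforth/Felkin–Anh control; with the C10–O bond anti to the carbonyl the reagent should pass the C10 methyl and not the substituted C1, giving the erythro (9S) epoxy alcohol.

Step 6
Reactants: 8 erythro vinyl carbinol
Product: 9 C9 triethylsilyl ether
Conditions: Et3SiOTf, 2,6-lutidine, CH2Cl2, −78 °C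
Reagents that add atoms: triethylsilyl trifluoromethanesulfonate, CC[Si](CC)(CC)OS(=O)(=O)C(F)(F)F
Why: Silylation of a hindered secondary alcohol with a silyl triflate and a hindered pyridine base, conditions that leave the epoxide closed.

Step 7
Reactants: 9 C9 triethylsilyl ether
Product: 11 α-silyloxy aldehyde (C8 aldehyde), via ozonide 10 (not isolated)
Conditions: O3, CH2Cl2, −78 °C; then PPh3, −78 → 23 °C
Reagents that add atoms: ozone, [O-][O+]=O
Why: Ozonolysis of the only alkene with reductive work-up; the α-silyloxy β,γ-epoxy aldehyde is taken on crude so that C9 meets neither base nor silica.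

**Eastern fragment (C5–C6–C7–C11–C12)**

Step 8
Reactants: 12 methacrolein; 13 ethyl (triphenylphosphoranylidene)acetate
Product: 14 ethyl (2E)-4-methylpenta-2,4-dienoate
Conditions: CH2Cl2, 0 → 23 °C
Reagents that add atoms: none
Why: Wittig olefination with a stabilised ylide, which adds 1,2 to the enal and, through reversible oxaphosphetane formation, should give the (E)-dienoate.

Step 9
Reactants: 14 ethyl (2E)-4-methylpenta-2,4-dienoate
Product: 15 (2E)-4-methylpenta-2,4-dien-1-ol
Conditions: i-Bu2AlH, CH2Cl2, −78 °C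
Reagents that add atoms: none
Why: 1,2-Reduction of the conjugated ester with i-Bu2AlH at low temperature, which leaves the diene untouched.

Step 10
Reactants: 15 (2E)-4-methylpenta-2,4-dien-1-ol
Product: 17 dienyl PMB ether, via sodium dienolate 16 (not isolated)
Conditions: NaH, THF/DMF, 0 °C; 4-methoxybenzyl chloride, Bu4NI (cat.), 0 → 23 °C
Reagents that add atoms: 4-methoxybenzyl chloride, COc1ccc(CCl)cc1
Why: Williamson ether synthesis; the primary alkoxide displaces the benzylic chloride, iodide catalysis keeping the temperature low enough to avoid diene polymerisation.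

Step 11
Reactants: 17 dienyl PMB ether
Product: 18 (Z)-allylboronate
Conditions: Ni(cod)2 (2.5 mol %), PCy3 (2.5 mol %), pinacolborane, toluene, 23 °C; filtered through deactivated silica
Reagents that add atoms: pinacolborane, CC1(C)OBOC1(C)C
Why: Nickel-catalysed 1,4-hydroboration of a 1,3-diene; the diene binds zerovalent nickel in its s-cis form, hydrogen goes to the substituted terminus (C6) and boron to the free methylene terminus (C12), so the anti π-allyl intermediate should give the C11=C7 alkene with the boryl-methyl group cis to C6, the (Z)-γ-substituted allylboronate.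

**Fragment union and elaboration to the precursor**

Step 12
Reactants: 11 α-silyloxy aldehyde; 18 (Z)-allylboronate
Product: 20 homoallylic alcohol (free 8-OH), via borate ester 19 (not isolated)
Conditions: toluene (2 M), 4 Å molecular sieves, 23 → 40 °C; then aq. NaHCO3
Reagents that add atoms: none
Why: Allylboration through a Zimmerman–Traxler chair; the axial (Z)-γ-substituent gives the 7,8-syn relation and the Cornforth arrangement of the aldehyde (C9–O anti to C=O, H9 toward the axial substituent, bulky C10 anti to the forming bond) should give 8,9-anti, so C7 (R) and C8 (S) are set from C9.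

Step 13
Reactants: 21 angelic acid
Product: 22 angelic 2,4,6-trichlorobenzoic mixed anhydride
Conditions: 2,4,6-trichlorobenzoyl chloride, Et3N, toluene, 23 °C; Et3N·HCl filtered off under argon, filtrate concentrated and kept as a toluene solution at −20 °C
Reagents that add atoms: 2,4,6-trichlorobenzoyl chloride, O=C(Cl)c1c(Cl)cc(Cl)cc1Cl
Why: Yamaguchi-type acyl substitution of the aroyl chloride by triethylammonium angelate; no nucleophilic catalyst is present, so the Z geometry should be kept, and the anhydride is made once on a scale that serves steps 14 and 24.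

Step 14
Reactants: 20 homoallylic alcohol; 22 angelic 2,4,6-trichlorobenzoic mixed anhydride
Product: 23 C8 angelate
Conditions: Et3N, toluene, 80 °C
Reagents that add atoms: none
Why: Yamaguchi-type esterification without a nucleophilic catalyst; the two ortho chlorines shield the aroyl carbonyl, so the alcohol attacks the angeloyl carbonyl, the known way to acylate hindered alcohols without isomerisation to the tiglate.

Step 15
Reactants: 23 C8 angelate
Product: 24 C5 primary alcohol
Conditions: DDQ, CH2Cl2/pH 7 buffer, 0 → 23 °C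
Reagents that add atoms: none
Why: Oxidative cleavage of the 4-methoxybenzyl ether by DDQ under buffered conditions, orthogonal to both silyl ethers, the ester and the epoxide.

Step 16
Reactants: 24 C5 primary alcohol
Product: 25 C5 aldehyde
Conditions: Dess–Martin periodinane, pyridine, CH2Cl2, 0 → 23 °C
Reagents that add atoms: none
Why: Dess–Martin oxidation of a primary alcohol; the aldehyde has no α-stereocentre and no β-leaving group.

Step 17
Reactants: 25 C5 aldehyde; 26 ethyltriphenylphosphonium iodide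
Product: 30 (Z)-C4 iodoalkene, via ethylidene ylide 27 (not isolated), via iodoethylphosphonium iodide 28 (not isolated), via iodo ylide 29 (not isolated)
Conditions: n-BuLi, THF, 23 °C; I2, −78 °C; NaN(SiMe3)2, −78 → −20 °C; then 25, −78 → −20 °C
Reagents that add atoms: iodine, II
Why: Stork–Zhao-type Wittig olefination with the non-stabilised α-iodo ylide; the kinetic cis-oxaphosphetane should place iodine cis to the chain and give the (Z)-C4 iodoalkene, and at −78 °C the ylide reacts with the aldehyde far faster than with the hindered ester.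

Step 18
Reactants: 30 (Z)-C4 iodoalkene
Product: 31 C9 alcohol
Conditions: HF·pyridine, pyridine, THF, 0 °C
Reagents that add atoms: none
Why: Fluoride-mediated desilylation; buffered HF·pyridine removes the secondary triethylsilyl ether far faster than the primary TBDPS ether, and the acidic medium prevents acyl migration from O8 to O9.

Step 19
Reactants: 31 C9 alcohol
Product: 32 C9 acetate
Conditions: Ac2O, pyridine, DMAP (cat.), CH2Cl2, 0 °C
Reagents that add atoms: acetic anhydride, CC(=O)OC(C)=O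
Why: Acylation with acetic anhydride and catalytic DMAP, fast enough that the neighbouring angelate should not migrate.

Step 20
Reactants: 32 C9 acetate
Product: 33 C3 primary alcohol
Conditions: Bu4NF, AcOH (1:1), THF, 0 → 23 °C
Reagents that add atoms: none
Why: Desilylation with fluoride buffered by acetic acid, which removes the remaining silyl ether without touching the two esters or the epoxide.

Step 21
Reactants: 33 C3 primary alcohol
Product: 34 seco iodoalkene aldehyde (cyclisation precursor)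
Conditions: Dess–Martin periodinane, pyridine, CH2Cl2, 0 °C; filtered and used at once
Reagents that add atoms: none
Why: Dess–Martin oxidation under pyridine buffering; the β,γ-epoxy aldehyde can open to a γ-hydroxy enal with base or on silica, so it is not chromatographed.

**Ring closure and completion**

Step 22
Reactants: 34 seco iodoalkene aldehyde
Product: 36 (4Z)-cyclodecen-3-ol, via alkenylchromium 35 (not isolated)
Conditions: CrCl2 (15 equiv), NiCl2 (0.2 equiv), degassed DMSO, 23 °C, slow addition of 34 (final 2 mM)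
Reagents that add atoms: none
Why: Nozaki–Hiyama–Kishi reaction: zerovalent nickel, formed from NiCl2 by CrCl2, inserts into the C4–I bond, the alkenyl group passes to trivalent chromium, and alkenylchromium 35 adds to the C3 aldehyde through a chromium-bound carbonyl, two CrCl2 being consumed per ring. The closest known reaction type is the macrocyclising alkenyl iodide–aldehyde coupling used for medium and large carbocycles. The ten-membered ring is closed end to end by a 10-exo-trig attack of C4 on the C3 carbonyl, helped by the two cis units (1,10-epoxide and (Z)-alkene) that bend the chain and by high dilution. The one new stereocentre, C3, is set by the folded transition state: the chromium-bound oxygen should lie on the outer face with H3 turned toward C6, and the C1 epoxide centre two atoms away decides on which face of the alkenyl plane the C2 tether runs; 3S is needed and is the least certain outcome of the step. Chemoselectivity (aldehyde over acetate, angelate and epoxide, no enolisation of the β,γ-epoxy aldehyde) follows from the low basicity of alkenylchromium, and the Z geometry is retained because trisubstituted alkenyl–metal species do not invert.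

Step 23
Reactants: 36 (4Z)-cyclodecen-3-ol
Product: 37 4,5-epoxy alcohol
Conditions: mCPBA, NaHCO3, CH2Cl2, −20 → 0 °C
Reagents that add atoms: 3-chloroperbenzoic acid, O=C(OO)c1cccc(Cl)c1
Why: Hydroxyl-directed (Henbest) peracid epoxidation; with H3 eclipsing C4=C5 toward C6 (minimal A(1,3) strain) the hydroxyl stands on the outer face at about 120° to the alkene plane, so oxygen should be delivered syn to it and give the threo 4,5-epoxide of the target, while the trisubstituted hydrogen-bonded alkene reacts ahead of the isopropenyl group and the electron-poor angelate.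

Step 24
Reactants: 37 4,5-epoxy alcohol; 22 angelic 2,4,6-trichlorobenzoic mixed anhydride
Product: 38 CNP0220329.1
Conditions: Et3N, toluene, 80 °C
Reagents that add atoms: none
Why: The same Yamaguchi-type mixed-anhydride angeloylation as in step 14, now on the C3 epoxy alcohol; no alkoxide is formed, so neither Payne rearrangement nor acyl migration is expected.

**Compound list**

1 | 3-[(tert-butyldiphenylsilyl)oxy]propanal | O=CCCO[Si](c1ccccc1)(c1ccccc1)C(C)(C)C | starting material
2 | ethyl 2-[bis(2,2,2-trifluoroethoxy)phosphoryl]propanoate | CCOC(=O)C(C)P(=O)(OCC(F)(F)F)OCC(F)(F)F | starting material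
3 | potassium salt of the α-carbanion of 2 | [K+].CCOC(=O)[C-](C)P(=O)(OCC(F)(F)F)OCC(F)(F)F | intermediate
4 | ethyl (2Z)-5-[(tert-butyldiphenylsilyl)oxy]-2-methylpent-2-enoate | CCOC(=O)/C(C)=C\CCO[Si](c1ccccc1)(c1ccccc1)C(C)(C)C | intermediate
5 | (2Z)-5-[(tert-butyldiphenylsilyl)oxy]-2-methylpent-2-en-1-ol | OC/C(C)=C\CCO[Si](c1ccccc1)(c1ccccc1)C(C)(C)C | intermediate
6 | [(2S,3R)-3-{2-[(tert-butyldiphenylsilyl)oxy]ethyl}-2-methyloxiran-2-yl]methanol | CC(C)(C)[Si](c1ccccc1)(c1ccccc1)OCC[C@H]1O[C@@]1(C)CO | intermediate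
7 | (2R,3R)-3-{2-[(tert-butyldiphenylsilyl)oxy]ethyl}-2-methyloxirane-2-carbaldehyde | CC(C)(C)[Si](c1ccccc1)(c1ccccc1)OCC[C@H]1O[C@@]1(C)C=O | intermediate
8 | (1S)-1-[(2S,3R)-3-{2-[(tert-butyldiphenylsilyl)oxy]ethyl}-2-methyloxiran-2-yl]prop-2-en-1-ol | CC(C)(C)[Si](c1ccccc1)(c1ccccc1)OCC[C@H]1O[C@@]1(C)[C@@H](O)C=C | intermediate
9 | (1S)-1-[(2R,3R)-3-{2-[(tert-butyldiphenylsilyl)oxy]ethyl}-2-methyloxiran-2-yl]prop-2-en-1-yl triethylsilyl ether | CC(C)(C)[Si](c1ccccc1)(c1ccccc1)OCC[C@H]1O[C@@]1(C)[C@@H](O[Si](CC)(CC)CC)C=C | intermediate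
10 | ozonide of 9 (1,2,4-trioxolan-3-yl in place of the vinyl group, both epimers at the trioxolane carbon) | CC(C)(C)[Si](c1ccccc1)(c1ccccc1)OCC[C@H]1O[C@@]1(C)[C@@H](O[Si](CC)(CC)CC)C1OCOO1 | intermediate
11 | (2R)-2-[(2R,3R)-3-{2-[(tert-butyldiphenylsilyl)oxy]ethyl}-2-methyloxiran-2-yl]-2-[(triethylsilyl)oxy]acetaldehyde | CC(C)(C)[Si](c1ccccc1)(c1ccccc1)OCC[C@H]1O[C@@]1(C)[C@@H](O[Si](CC)(CC)CC)C=O | intermediate
12 | methacrolein, 2-methylprop-2-enal | C=C(C)C=O | starting material
13 | ethyl (triphenylphosphoranylidene)acetate | CCOC(=O)C=P(c1ccccc1)(c1ccccc1)c1ccccc1 | starting material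
14 | ethyl (2E)-4-methylpenta-2,4-dienoate | CCOC(=O)/C=C/C(C)=C | intermediate
15 | (2E)-4-methylpenta-2,4-dien-1-ol | OC/C=C/C(C)=C | intermediate
16 | sodium (2E)-4-methylpenta-2,4-dien-1-olate | [Na+].[O-]C/C=C/C(C)=C | intermediate
17 | 1-methoxy-4-({[(2E)-4-methylpenta-2,4-dien-1-yl]oxy}methyl)benzene | C=C(C)/C=C/COCc1ccc(OC)cc1 | intermediate
18 | 2-{(2Z)-5-[(4-methoxybenzyl)oxy]-2-methylpent-2-en-1-yl}-4,4,5,5-tetramethyl-1,3,2-dioxaborolane | CC1(C)OB(C/C(C)=C\CCOCc2ccc(OC)cc2)OC1(C)C | intermediate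
19 | pinacol borate ester of 20 (B(pin) on O8) | CC(C)(C)[Si](c1ccccc1)(c1ccccc1)OCC[C@H]1O[C@@]1(C)[C@@H](O[Si](CC)(CC)CC)[C@@H](OB2OC(C)(C)C(C)(C)O2)[C@@H](C(C)=C)CCOCc3ccc(OC)cc3 | intermediate
20 | (1S,2S,3R)-1-[(2R,3R)-3-{2-[(tert-butyldiphenylsilyl)oxy]ethyl}-2-methyloxiran-2-yl]-3-{2-[(4-methoxybenzyl)oxy]ethyl}-4-methyl-1-[(triethylsilyl)oxy]pent-4-en-2-ol | CC(C)(C)[Si](c1ccccc1)(c1ccccc1)OCC[C@H]1O[C@@]1(C)[C@@H](O[Si](CC)(CC)CC)[C@@H](O)[C@@H](C(C)=C)CCOCc2ccc(OC)cc2 | intermediate
21 | angelic acid, (2Z)-2-methylbut-2-enoic acid | C/C=C(C)\C(=O)O | starting material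
22 | (2Z)-2-methylbut-2-enoic 2,4,6-trichlorobenzoic anhydride | C/C=C(C)\C(=O)OC(=O)c1c(Cl)cc(Cl)cc1Cl | intermediate
23 | (1S,2S,3R)-1-[(2R,3R)-3-{2-[(tert-butyldiphenylsilyl)oxy]ethyl}-2-methyloxiran-2-yl]-3-{2-[(4-methoxybenzyl)oxy]ethyl}-4-methyl-1-[(triethylsilyl)oxy]pent-4-en-2-yl (2Z)-2-methylbut-2-enoate | CC(C)(C)[Si](c1ccccc1)(c1ccccc1)OCC[C@H]1O[C@@]1(C)[C@@H](O[Si](CC)(CC)CC)[C@@H](OC(=O)/C(C)=C\C)[C@@H](C(C)=C)CCOCc2ccc(OC)cc2 | intermediate
24 | (1S,2S,3R)-1-[(2R,3R)-3-{2-[(tert-butyldiphenylsilyl)oxy]ethyl}-2-methyloxiran-2-yl]-3-(2-hydroxyethyl)-4-methyl-1-[(triethylsilyl)oxy]pent-4-en-2-yl (2Z)-2-methylbut-2-enoate | CC(C)(C)[Si](c1ccccc1)(c1ccccc1)OCC[C@H]1O[C@@]1(C)[C@@H](O[Si](CC)(CC)CC)[C@@H](OC(=O)/C(C)=C\C)[C@@H](C(C)=C)CCO | intermediate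
25 | (1S,2S,3R)-1-[(2R,3R)-3-{2-[(tert-butyldiphenylsilyl)oxy]ethyl}-2-methyloxiran-2-yl]-4-methyl-3-(2-oxoethyl)-1-[(triethylsilyl)oxy]pent-4-en-2-yl (2Z)-2-methylbut-2-enoate | CC(C)(C)[Si](c1ccccc1)(c1ccccc1)OCC[C@H]1O[C@@]1(C)[C@@H](O[Si](CC)(CC)CC)[C@@H](OC(=O)/C(C)=C\C)[C@@H](C(C)=C)CC=O | intermediate
26 | ethyltriphenylphosphonium iodide | [I-].CC[P+](c1ccccc1)(c1ccccc1)c1ccccc1 | starting material
27 | ethylidenetriphenylphosphorane | CC=P(c1ccccc1)(c1ccccc1)c1ccccc1 | intermediate
28 | (1-iodoethyl)triphenylphosphonium iodide | [I-].CC(I)[P+](c1ccccc1)(c1ccccc1)c1ccccc1 | intermediate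
29 | (1-iodoethylidene)triphenylphosphorane | CC(I)=P(c1ccccc1)(c1ccccc1)c1ccccc1 | intermediate
30 | (1S,2S,3R)-1-[(2R,3R)-3-{2-[(tert-butyldiphenylsilyl)oxy]ethyl}-2-methyloxiran-2-yl]-3-[(2Z)-3-iodobut-2-en-1-yl]-4-methyl-1-[(triethylsilyl)oxy]pent-4-en-2-yl (2Z)-2-methylbut-2-enoate | CC(C)(C)[Si](c1ccccc1)(c1ccccc1)OCC[C@H]1O[C@@]1(C)[C@@H](O[Si](CC)(CC)CC)[C@@H](OC(=O)/C(C)=C\C)[C@@H](C(C)=C)C/C=C(C)\I | intermediate
31 | (1S,2S,3R)-1-[(2S,3R)-3-{2-[(tert-butyldiphenylsilyl)oxy]ethyl}-2-methyloxiran-2-yl]-1-hydroxy-3-[(2Z)-3-iodobut-2-en-1-yl]-4-methylpent-4-en-2-yl (2Z)-2-methylbut-2-enoate | CC(C)(C)[Si](c1ccccc1)(c1ccccc1)OCC[C@H]1O[C@@]1(C)[C@@H](O)[C@@H](OC(=O)/C(C)=C\C)[C@@H](C(C)=C)C/C=C(C)\I | intermediate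
32 | (1S,2S,3R)-1-acetoxy-1-[(2R,3R)-3-{2-[(tert-butyldiphenylsilyl)oxy]ethyl}-2-methyloxiran-2-yl]-3-[(2Z)-3-iodobut-2-en-1-yl]-4-methylpent-4-en-2-yl (2Z)-2-methylbut-2-enoate | CC(C)(C)[Si](c1ccccc1)(c1ccccc1)OCC[C@H]1O[C@@]1(C)[C@@H](OC(C)=O)[C@@H](OC(=O)/C(C)=C\C)[C@@H](C(C)=C)C/C=C(C)\I | intermediate
33 | (1S,2S,3R)-1-acetoxy-1-[(2R,3R)-3-(2-hydroxyethyl)-2-methyloxiran-2-yl]-3-[(2Z)-3-iodobut-2-en-1-yl]-4-methylpent-4-en-2-yl (2Z)-2-methylbut-2-enoate | OCC[C@H]1O[C@@]1(C)[C@@H](OC(C)=O)[C@@H](OC(=O)/C(C)=C\C)[C@@H](C(C)=C)C/C=C(C)\I | intermediate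
34 | (1S,2S,3R)-1-acetoxy-3-[(2Z)-3-iodobut-2-en-1-yl]-4-methyl-1-[(2R,3R)-2-methyl-3-(2-oxoethyl)oxiran-2-yl]pent-4-en-2-yl (2Z)-2-methylbut-2-enoate | O=CC[C@H]1O[C@@]1(C)[C@@H](OC(C)=O)[C@@H](OC(=O)/C(C)=C\C)[C@@H](C(C)=C)C/C=C(C)\I | intermediate
35 | alkenylchromium dichloride from 34 (CrCl2 on C4 in place of iodine, trivalent chromium, Z geometry kept) | O=CC[C@H]1O[C@@]1(C)[C@@H](OC(C)=O)[C@@H](OC(=O)/C(C)=C\C)[C@@H](C(C)=C)C/C=C(C)\[Cr](Cl)Cl | intermediate
36 | (1R,3S,4Z,7R,8S,9S,10R)-9-acetoxy-1,10-epoxy-3-hydroxy-4,10-dimethyl-7-(prop-1-en-2-yl)cyclodec-4-en-8-yl (2Z)-2-methylbut-2-enoate | C=C(C)[C@H]1C/C=C(C)\[C@@H](O)C[C@H]2O[C@@]2(C)[C@@H](OC(C)=O)[C@H]1OC(=O)/C(C)=C\C | intermediate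
37 | (1R,3S,4R,5S,7R,8S,9S,10R)-9-acetoxy-1,10:4,5-diepoxy-3-hydroxy-4,10-dimethyl-7-(prop-1-en-2-yl)cyclodecan-8-yl (2Z)-2-methylbut-2-enoate | C=C(C)[C@H]1C[C@@H]2O[C@]2(C)[C@@H](O)C[C@H]2O[C@@]2(C)[C@@H](OC(C)=O)[C@H]1OC(=O)/C(C)=C\C | intermediate
38 | CNP0220329.1, (1R,3S,4S,5S,7R,8S,9S,10R)-9-acetoxy-1,10:4,5-diepoxy-4,10-dimethyl-7-(prop-1-en-2-yl)cyclodecane-3,8-diyl bis[(2Z)-2-methylbut-2-enoate] | C=C(C)[C@H]1C[C@@H]2O[C@]2(C)[C@@H](OC(=O)/C(C)=C\C)C[C@H]2O[C@@]2(C)[C@@H](OC(C)=O)[C@H]1OC(=O)/C(C)=C\C | target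

**Step count**

Total step count: 24. Longest linear sequence: 19 (steps 1–7, 12 and 14–24); steps 8–11 form the eastern branch and step 13 prepares the acylating agent.

**Steps most likely to fail**

Step 22. The ring closure may proceed with poor facial selectivity at C3, since only the fold of the chain differentiates the two aldehyde faces. The fallback sets out from 36 obtained as a mixture of C3 epimers. Dess–Martin oxidation (pyridine, CH2Cl2, 0 °C) converts both epimers into one enone, (1R,4Z,7R,8S,9S,10R)-9-acetoxy-1,10-epoxy-4,10-dimethyl-3-oxo-7-(prop-1-en-2-yl)cyclodec-4-en-8-yl (2Z)-2-methylbut-2-enoate F1. A Corey–Bakshi–Shibata reduction ((R)-2-methyl-CBS-oxazaborolidine, catecholborane, toluene, −78 °C), in which the α-methyl alkenyl side acts as the large group, should then return 36 with the 3S configuration. C3 is thereby set by the reagent and not by the macrocyclisation.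

Step 23. Oxygen may be transferred to the wrong face of C4=C5, or the isopropenyl group may be oxidised in competition. The fallback sets out from 36 and reverses the last two operations. Acylation with mixed anhydride 22 (Et3N, toluene, 80 °C) gives the 3,8-diangelate (1R,3S,4Z,7R,8S,9S,10R)-9-acetoxy-1,10-epoxy-4,10-dimethyl-7-(prop-1-en-2-yl)cyclodec-4-ene-3,8-diyl bis[(2Z)-2-methylbut-2-enoate] F2. Dimethyldioxirane (acetone, −20 °C) should then epoxidise the strained ring alkene from its exposed outer face without any hydroxyl direction, which arrives directly at 38.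

Step 5. The Grignard addition may show low facial selectivity, because the C10 methyl and the ring carbon C1 differ little in size. The fallback sets out from 8 obtained as a mixture of C9 epimers. Dess–Martin oxidation gives the epoxy enone 1-[(2R,3R)-3-{2-[(tert-butyldiphenylsilyl)oxy]ethyl}-2-methyloxiran-2-yl]prop-2-en-1-one F3. Reduction with Zn(BH4)2 (Et2O, −78 °C), in which zinc bridges the carbonyl and epoxide oxygens and hydride enters from the open face, should give the erythro alcohol and so returns to 8.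

Further compounds

F1 | step 22 | (1R,4Z,7R,8S,9S,10R)-9-acetoxy-1,10-epoxy-4,10-dimethyl-3-oxo-7-(prop-1-en-2-yl)cyclodec-4-en-8-yl (2Z)-2-methylbut-2-enoate | C=C(C)[C@H]1C/C=C(C)\C(=O)C[C@H]2O[C@@]2(C)[C@@H](OC(C)=O)[C@H]1OC(=O)/C(C)=C\C
F2 | step 23 | (1R,3S,4Z,7R,8S,9S,10R)-9-acetoxy-1,10-epoxy-4,10-dimethyl-7-(prop-1-en-2-yl)cyclodec-4-ene-3,8-diyl bis[(2Z)-2-methylbut-2-enoate] | C=C(C)[C@H]1C/C=C(C)\[C@@H](OC(=O)/C(C)=C\C)C[C@H]2O[C@@]2(C)[C@@H](OC(C)=O)[C@H]1OC(=O)/C(C)=C\C
F3 | step 5 | 1-[(2R,3R)-3-{2-[(tert-butyldiphenylsilyl)oxy]ethyl}-2-methyloxiran-2-yl]prop-2-en-1-one | CC(C)(C)[Si](c1ccccc1)(c1ccccc1)OCC[C@H]1O[C@@]1(C)C(=O)C=C
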